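**Plan**
Retrosynthesis: the esters and the C1 enone are adjusted last. The seven-membered ring is cut at C8–C9 and C6–C7, which releases C7–C8 as a two-carbon unit (ethyl vinyl ether). Then C5=C6 (boron-Wittig), C5–C11 and C4–C10 (ketene [2+2]), and C1–C2 (vinylogous aldol) are cut.
Forward: open chain, then cyclobutane and six-membered ring together (step 8), then the seven-membered ring (step 12), then O9, O7, the esters and the enone.
Enabling feature: C5 and C10 are the 1,3-related corners of the cyclobutane C4–C5–C11–C10. Their substituents C6 and C9 both stand on the face opposite the C1–C2–C3 bridge (1,3-diaxial), so only two carbons are missing. The C7/C9 1,3-dioxygen pattern polarises that unit as an α-oxygenated vinyl anion.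
C6 is fully substituted and cyclobutylcarbinyl. A radical or cation there would open or expand the four-membered ring, so C6 is delivered by a 1,2-shift from boron.
Stereochemistry: a catalyst-set C1 carbinol relays to C4, C10 and C11 through allylic strain and is erased at the end. C5 comes from face-selective protonation, C9 from ligand-controlled Cu–B addition, and C7 from an anti-selective Evans–Tishchenko reduction.

Key step: step 12

Remark (numbering): longipinane numbering is used. C1 (C=O), C2=C3(CH3), C4, C5, C6(CH3)2, C7 (O-angeloyl), C8, C9 (O-isovaleryl), C10(CH3), C11.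
Remark (assumption): the sense of induction in the two catalyst-controlled steps (5 and 13) is assigned by analogy. If it proves opposite, the mirror-image catalyst or ligand is used.

**Step 1**
Reactants: 1 1,1-dimethoxypropan-2-one; 2 triethyl phosphonoacetate
Product: 3 ethyl (E)-4,4-dimethoxy-3-methylbut-2-enoate
Conditions: NaH, THF, 0 °C → rt
Reagents that add atoms: none
Why: In this Horner–Wadsworth–Emmons olefination the reversible addition of the stabilised anion should place the bulkier dimethoxymethyl group trans to the ester (E).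

**Step 2**
Reactants: 3 ethyl (E)-4,4-dimethoxy-3-methylbut-2-enoate
Product: 4 (E)-4,4-dimethoxy-3-methylbut-2-en-1-ol
Conditions: DIBAL-H (2.2 equiv), CH2Cl2, −78 °C; Rochelle salt
Reagents that add atoms: none
Why: DIBAL-H reduces the enoate 1,2 to the allylic alcohol and leaves the acetal and the alkene geometry untouched.

**Step 3**
Reactants: 4 (E)-4,4-dimethoxy-3-methylbut-2-en-1-ol
Product: 5 (E)-4,4-dimethoxy-3-methylbut-2-enal
Conditions: MnO2, CH2Cl2, rt
Reagents that add atoms: none
Why: MnO2 allylic oxidation is neutral, so the acetal and the E-alkene should survive.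

**Step 4**
Reactants: 6 methyl 3-methylbut-2-enoate
Product: 7 1-methoxy-3-methyl-1-(tert-butyldimethylsilyloxy)buta-1,3-diene
Conditions: LDA, THF, −78 °C; TBSCl, DMPU
Reagents that add atoms: tert-butyldimethylsilyl chloride CC(C)(C)[Si](C)(C)Cl
Why: γ-Deprotonation of the senecioate followed by O-silylation gives the silyl dienol ether (extended silyl ketene acetal formation).

**Step 5**
Reactants: 5 (E)-4,4-dimethoxy-3-methylbut-2-enal; 7 silyl dienol ether
Product: 8 methyl (2E,5S,6E)-5-hydroxy-8,8-dimethoxy-3,7-dimethylocta-2,6-dienoate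
Conditions: SiCl4 (1.1 equiv), (S,S)-binaphthyldiamine-derived bisphosphoramide (5 mol %), i-Pr2NEt (10 mol %), CH2Cl2, −78 °C; aq. NaHCO3
Reagents that add atoms: none
Why: In this catalytic asymmetric vinylogous Mukaiyama aldol reaction the chiral Lewis-base-bound silicon cation binds only the aldehyde, the dienol ether attacks through its unhindered γ-carbon, the catalyst sets the (S)-carbinol (future C1), and free SiCl4 is too weak an acid to ionise the acetal at −78 °C.

**Step 6**
Reactants: 8 hydroxy ester
Product: 9 methyl (2E,5S,6E)-5-(tert-butyldimethylsilyloxy)-8,8-dimethoxy-3,7-dimethylocta-2,6-dienoate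
Conditions: TBSCl, imidazole, DMF, rt
Reagents that add atoms: tert-butyldimethylsilyl chloride CC(C)(C)[Si](C)(C)Cl
Why: Standard silylation is used, and silyl triflates are avoided because they would attack the acetal.

**Step 7**
Reactants: 9 silyl ether ester
Product: 10 potassium (2E,5S,6E)-5-(tert-butyldimethylsilyloxy)-8,8-dimethoxy-3,7-dimethylocta-2,6-dienoate
Conditions: KOSiMe3, THF, rt
Reagents that add atoms: potassium trimethylsilanolate [K+].[O-][Si](C)(C)C
Why: Anhydrous silanolate cleavage of the methyl ester gives the carboxylate salt without aqueous acid, so the acetal and silyl ether stay intact.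

**Step 8**
Reactants: 10 potassium carboxylate
Product: 13 4-(tert-butyldimethylsilyloxy)-7-(dimethoxymethyl)-7-methyl-2-methylenebicyclo[3.1.1]heptan-6-one, via acid chloride 11 (not isolated), via vinylketene 12 (not isolated)
Conditions: (COCl)2 (1.0 equiv), toluene, 0 °C; then slow addition to Et3N, toluene, 110 °C (high dilution)
Reagents that add atoms: none
Why: In this intramolecular vinylketene–alkene [2+2] cycloaddition, HCl is lost through the γ-methyl group cis to the acyl chloride, the ketene carbonyl carbon (C5) bonds to the less substituted C11 while charge builds at tertiary C10, which closes onto C4, so the bridged bicyclo[3.1.1] ketone should form; suprafacial addition to the E-alkene puts CH(OMe)2 anti to the three-atom bridge, and allylic 1,3-strain (C1–H inside next to the C10 methyl, OTBS outside) lets the (S)-carbinol select the alkene face and fix C4, C10 and C11.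

**Step 9**
Reactants: 14 bis(pinacolboryl)methane
Product: 15 1,1-bis(pinacolboryl)ethane
Conditions: LiTMP, THF, 0 °C; MeI
Reagents that add atoms: iodomethane CI
Why: The doubly boron-stabilised carbanion forms readily and is C-methylated (alkylation of a geminal diboronate).

**Step 10**
Reactants: 13 bicyclic ketone; 15 1,1-bis(pinacolboryl)ethane
Product: 16 pinacol 1-[4-(tert-butyldimethylsilyloxy)-7-(dimethoxymethyl)-7-methyl-2-methylenebicyclo[3.1.1]heptan-6-ylidene]ethylboronate (C5=C6 alkenyl boronate; geometric isomers of no consequence)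
Conditions: LiTMP, THF, 0 °C; then 13, −78 °C → rt
Reagents that add atoms: none
Why: In this boron-Wittig olefination the strained cyclobutanone cannot enolise (both α-carbons are bridgeheads), so it should take up the diboryl carbanion, and syn loss of borate then gives the tetrasubstituted alkenyl boronate.

**Step 11**
Reactants: 16 alkenyl boronate
Product: 18 pinacol 2-[4-(tert-butyldimethylsilyloxy)-7-(dimethoxymethyl)-7-methyl-2-methylenebicyclo[3.1.1]heptan-6-yl]propan-2-ylboronate (C6 cis to C9; C5–H on the side of the three-atom bridge), via lithium methylboronate complex 17 (not isolated)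
Conditions: MeLi, THF, −78 °C; 2,6-di-tert-butylpyridinium triflate, −78 → −20 °C
Reagents that add atoms: methyllithium [Li]C
Why: Proposed new method: MeLi adds to boron, the alkenylboronate complex 17 is protonated at its nucleophilic β-carbon C5, and as charge develops at C6 the methyl group shifts from boron to C6 (electrophile-induced 1,2-metallate rearrangement), which gives the tertiary boronic ester without a free C6 cation; the closest known reaction types are the acid-induced alkyl shift of alkenyl(trialkyl)borates and the halogen-, selenium- and carbenium-induced shifts of vinylboronic ester ate complexes; the bulky acid can reach C5 only from the face of the C1–C3 bridge because the other face is covered by the dimethoxymethyl group on C10, so H ends syn to the bridge and C6 cis to C9.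

**Step 12**
Reactants: 18 tertiary boronic ester; 19 ethyl vinyl ether
Product: 24 (1S)-1-(tert-butyldimethylsilyloxy)-3-methylenelongipin-8-en-7-one, via 1-ethoxyvinyllithium 20 (not isolated), via boronate complex 21 (not isolated), via α-ethoxy boronic ester 22 (not isolated), via β-methoxy ketone 23 (not isolated)
Conditions: 19, t-BuLi, THF, −78 → 0 °C; 18, −78 → −40 °C; TMSOTf, 2,6-di-tert-butylpyridine, −78 °C; aq. NaOH, H2O2, 0 °C → rt; DBU (cat.), CH2Cl2, rt
Reagents that add atoms: hydrogen peroxide OO
Why: Proposed new method: 20 adds to the boron of 18 to give complex 21, whose ethoxyvinyl group is a very electron-rich enol ether (donation from oxygen and from the B–C σ bonds); TMSOTf ionises the neighbouring dimethyl acetal, C8 attacks the C9 oxocarbenium ion, and the charge building at C7 is discharged at once by 1,2-shift of tertiary C6 from boron to C7, so both bonds arise in one polar cascade and C6 never becomes a radical or cation that would open or expand the cyclobutane. The closest known reaction types are the electrophile-induced 1,2-metallate rearrangements of vinyl- and α-alkoxyvinyl-boron ate complexes with carbon electrophiles (aldehydes, carbenium and iminium ions; 1,3-diols or ketones after oxidation) and the Mukaiyama-type addition of enol ethers to acetals; the ring-closing mode and the tertiary cyclobutylcarbinyl migrating group are new. Ring closure: C8–C9 formation first closes an eight-membered boracycle (C9–C10–C11–C5–C6–B–C7–C8), which the shift contracts to the seven-membered carbocycle with boron exocyclic on C7; the ethoxy group gives the C7 cation enough lifetime for the B–C6 bond to align, so the anti-periplanar geometry of a concerted addition, impossible in this ring size, is not required. C6 migrates with retention and C5 and C10 are untouched; the new centres C7 and C9 in 22 need no control, because peroxide turns C7 into the ketone (loss of ethanol) and base expels methanol from C9 to give enone 24. Needed selectivities: 20 must attack boron only (acetal, silyl ether and 1,1-disubstituted alkene are inert to it at −78 °C), and the silyl triflate must ionise the acetal rather than silylate C8 or strip pinacolate; the 1,3-diaxial contact of C9 with the borate, the hindered base and the low temperature favour the intramolecular path.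

**Step 13**
Reactants: 24 tricyclic enone
Product: 26 (1S)-1-(tert-butyldimethylsilyloxy)-9-hydroxy-3-methylenelongipinan-7-one (O9 on the C11/C1 side), via 9-boryl ketone 25 (not isolated)
Conditions: CuCl, NaOt-Bu, (R,S)-Josiphos (5 mol %), B2pin2, MeOH, THF, rt; then NaBO3·4H2O, THF/H2O
Reagents that add atoms: sodium perborate [Na+].[Na+].O[B-]1(O)OO[B-](O)(O)OO1
Why: In this copper-catalysed asymmetric conjugate borylation of a cyclic enone followed by stereoretentive oxidation, the two faces of C9 differ only through the remote C1–C3 bridge, so the chiral ligand should decide the C9 configuration, and the unactivated methylene group is inert.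

**Step 14**
Reactants: 26 β-hydroxy ketone; 27 3-methylbutanal
Product: 28 (1S)-1-(tert-butyldimethylsilyloxy)-7-hydroxy-3-methylenelongipinan-9-yl 3-methylbutanoate (O7 trans to O9)
Conditions: SmI2 (30 mol %), 27 (6 equiv), THF, −10 °C
Reagents that add atoms: none
Why: In this Evans–Tishchenko reduction the hemiacetal of O9 with 27 and the C7 ketone bind Sm(III), and hydride passes through a six-membered transition state to the C7 face on which O9 stands, so O7 ends 1,3-anti, the isovaleryl group is left on O9, and the diol is differentiated in one step.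

**Step 15**
Reactants: 28 hydroxy ester; 29 angelic acid
Product: 31 (1S)-1-(tert-butyldimethylsilyloxy)-9-(3-methylbutanoyloxy)-3-methylenelongipinan-7-yl (Z)-2-methylbut-2-enoate, via mixed anhydride 30 (not isolated)
Conditions: 29, 2,4,6-trichlorobenzoyl chloride, Et3N, toluene, rt; then 28, 80 °C
Reagents that add atoms: none
Why: This Yamaguchi esterification is run without a nucleophilic catalyst, so the activated anhydride acylates the hindered neopentylic alcohol while the reversible conjugate addition that would turn angelate into tiglate is avoided.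

**Step 16**
Reactants: 31 silyl ether diester
Product: 32 (1S)-1-hydroxy-9-(3-methylbutanoyloxy)-3-methylenelongipinan-7-yl (Z)-2-methylbut-2-enoate
Conditions: HF·pyridine, THF, 0 °C → rt
Reagents that add atoms: none
Why: Buffered fluoride desilylation leaves both esters and the Z-alkene untouched.

**Step 17**
Reactants: 32 C1 alcohol
Product: 34 target 7-angeloyloxy-9-isovaleryloxylongipin-2-en-1-one, via 3-methylene ketone 33 (not isolated)
Conditions: Dess–Martin periodinane, NaHCO3, CH2Cl2, 0 °C → rt; then DBU (cat.), CH2Cl2, rt
Reagents that add atoms: none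
Why: Dess–Martin oxidation erases the relay stereocentre, and base moves the β,γ-double bond into conjugation; C11 is a bridgehead and cannot enolise, so only the C2=C3 enone can form and no stereocentre is at risk.

**Compound list**
1 | 1,1-dimethoxypropan-2-one | CC(=O)C(OC)OC | starting material
2 | triethyl phosphonoacetate | CCOC(=O)CP(=O)(OCC)OCC | starting material
3 | ethyl (E)-4,4-dimethoxy-3-methylbut-2-enoate | CCOC(=O)/C=C(\C)C(OC)OC | intermediate
4 | (E)-4,4-dimethoxy-3-methylbut-2-en-1-ol | OC/C=C(\C)C(OC)OC | intermediate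
5 | (E)-4,4-dimethoxy-3-methylbut-2-enal | O=C/C=C(\C)C(OC)OC | intermediate
6 | methyl 3-methylbut-2-enoate | COC(=O)C=C(C)C | starting material
7 | 1-methoxy-3-methyl-1-(tert-butyldimethylsilyloxy)buta-1,3-diene | COC(O[Si](C)(C)C(C)(C)C)=CC(C)=C | intermediate
8 | methyl (2E,5S,6E)-5-hydroxy-8,8-dimethoxy-3,7-dimethylocta-2,6-dienoate | COC(=O)/C=C(\C)C[C@H](O)/C=C(\C)C(OC)OC | intermediate
9 | 5-O-TBS ether of 8 | COC(=O)/C=C(\C)C[C@H](O[Si](C)(C)C(C)(C)C)/C=C(\C)C(OC)OC | intermediate
10 | potassium carboxylate from 9 | [K+].[O-]C(=O)/C=C(\C)C[C@H](O[Si](C)(C)C(C)(C)C)/C=C(\C)C(OC)OC | intermediate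
11 | acid chloride | O=C(Cl)/C=C(\C)C[C@H](O[Si](C)(C)C(C)(C)C)/C=C(\C)C(OC)OC | intermediate
12 | vinylketene | O=C=CC(=C)C[C@H](O[Si](C)(C)C(C)(C)C)/C=C(\C)C(OC)OC | intermediate
13 | bicyclic C5 ketone (CH(OMe)2 on C10 anti to the C1–C3 bridge; OTBS on C1 trans to C10) | COC(OC)[C@@]2(C)[C@@H]3[C@@H](O[Si](C)(C)C(C)(C)C)CC(=C)[C@H]2C3=O | intermediate
14 | bis(pinacolboryl)methane | C(B1OC(C)(C)C(C)(C)O1)B2OC(C)(C)C(C)(C)O2 | starting material
15 | 1,1-bis(pinacolboryl)ethane | CC(B1OC(C)(C)C(C)(C)O1)B2OC(C)(C)C(C)(C)O2 | intermediate
16 | C5=C6 alkenyl boronate | COC(OC)[C@@]2(C)[C@@H]3[C@@H](O[Si](C)(C)C(C)(C)C)CC(=C)[C@H]2C3=C(C)B4OC(C)(C)C(C)(C)O4 | intermediate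
17 | lithium methylboronate complex | [Li+].COC(OC)[C@@]2(C)[C@@H]3[C@@H](O[Si](C)(C)C(C)(C)C)CC(=C)[C@H]2C3=C(C)[B-]4(C)OC(C)(C)C(C)(C)O4 | intermediate
18 | tertiary C6 boronic ester (C6 cis to C9) | COC(OC)[C@@]2(C)[C@@H]3[C@@H](O[Si](C)(C)C(C)(C)C)CC(=C)[C@H]2[C@@H]3C(C)(C)B4OC(C)(C)C(C)(C)O4 | intermediate
19 | ethyl vinyl ether | C=COCC | starting material
20 | 1-ethoxyvinyllithium | [Li]C(=C)OCC | intermediate
21 | lithium (1-ethoxyvinyl)boronate complex | [Li+].COC(OC)[C@@]2(C)[C@@H]3[C@@H](O[Si](C)(C)C(C)(C)C)CC(=C)[C@H]2[C@@H]3C(C)(C)[B-]4(C(=C)OCC)OC(C)(C)C(C)(C)O4 | intermediate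
22 | tricyclic 7-ethoxy-7-boryl-9-methoxy compound (C7 and C9 epimers) | CCOC1(B4OC(C)(C)C(C)(C)O4)CC(OC)[C@@]2(C)[C@@H]3[C@@H](O[Si](C)(C)C(C)(C)C)CC(=C)[C@H]2[C@@H]3C1(C)C | intermediate
23 | 9-methoxy 7-ketone (C9 epimers) | O=C1CC(OC)[C@@]2(C)[C@@H]3[C@@H](O[Si](C)(C)C(C)(C)C)CC(=C)[C@H]2[C@@H]3C1(C)C | intermediate
24 | (1S)-1-(TBSO)-3-methylenelongipin-8-en-7-one | O=C1C=C[C@@]2(C)[C@@H]3[C@@H](O[Si](C)(C)C(C)(C)C)CC(=C)[C@H]2[C@@H]3C1(C)C | intermediate
25 | 9-(pinacolboryl) 7-ketone | O=C1C[C@@H](B4OC(C)(C)C(C)(C)O4)[C@@]2(C)[C@@H]3[C@@H](O[Si](C)(C)C(C)(C)C)CC(=C)[C@H]2[C@@H]3C1(C)C | intermediate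
26 | 9-hydroxy 7-ketone | O=C1C[C@@H](O)[C@@]2(C)[C@@H]3[C@@H](O[Si](C)(C)C(C)(C)C)CC(=C)[C@H]2[C@@H]3C1(C)C | intermediate
27 | 3-methylbutanal | CC(C)CC=O | starting material
28 | 7-hydroxy 9-isovalerate (O7 trans to O9) | O[C@@H]1C[C@@H](OC(=O)CC(C)C)[C@@]2(C)[C@@H]3[C@@H](O[Si](C)(C)C(C)(C)C)CC(=C)[C@H]2[C@@H]3C1(C)C | intermediate
29 | angelic acid, (Z)-2-methylbut-2-enoic acid | C/C=C(/C)C(=O)O | starting material
30 | angelic 2,4,6-trichlorobenzoic anhydride | C/C=C(/C)C(=O)OC(=O)c1c(Cl)cc(Cl)cc1Cl | intermediate
31 | 7-angelate 9-isovalerate 1-O-TBS | C/C=C(/C)C(=O)O[C@@H]1C[C@@H](OC(=O)CC(C)C)[C@@]2(C)[C@@H]3[C@@H](O[Si](C)(C)C(C)(C)C)CC(=C)[C@H]2[C@@H]3C1(C)C | intermediate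
32 | 7-angelate 9-isovalerate 1-ol | C/C=C(/C)C(=O)O[C@@H]1C[C@@H](OC(=O)CC(C)C)[C@@]2(C)[C@@H]3[C@@H](O)CC(=C)[C@H]2[C@@H]3C1(C)C | intermediate
33 | 3-methylene 1-ketone | C/C=C(/C)C(=O)O[C@@H]1C[C@@H](OC(=O)CC(C)C)[C@@]2(C)[C@@H]3C(=O)CC(=C)[C@H]2[C@@H]3C1(C)C | intermediate
34 | target CNP0240547.2 | C/C=C(/C)C(=O)O[C@@H]1C[C@@H](OC(=O)CC(C)C)[C@@]2(C)[C@@H]3C(=O)C=C(C)[C@H]2[C@@H]3C1(C)C | target

**Step count**
Total steps: 17. Longest linear sequence: 15 (steps 1–3, 5–8, 10–17).

**Steps most likely to fail**

Step 12 (ring-closing boronate shift).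
- What may go wrong: slow complexation at the hindered boron; silylation or protonation of the ethoxyvinyl group instead of attack on the oxocarbenium ion; loss of pinacolate to the silyl triflate.
- Fallback (known chemistry, the two bonds made one after the other): from 18, Zweifel olefination with 20 (then I2, NaOMe) should give the enol ether F1.
- Aqueous oxalic acid cleaves the enol ether and the acetal to the keto aldehyde F2.
- Intramolecular aldol condensation (KOH, MeOH) closes C8–C9 and returns to 24.

Step 11 (protonative methyl shift).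
- What may go wrong: protodeboronation at C6 instead of migration; poor facial selectivity of proton delivery as the 1,3-diaxial strain between C6 and C9 builds up.
- Fallback (known chemistry): from 13, Horner–Wadsworth–Emmons olefination with diethyl (1-cyanoethyl)phosphonate gives the cyclobutylidene nitrile F3.
- Conjugate reduction with a bulky ligated copper hydride, which approaches from the side of the three-atom bridge, gives the nitrile F4.
- LDA and MeI give the tertiary nitrile F5.
- MeLi followed by aqueous acid gives the keto aldehyde F2, and aldol condensation returns to 24.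

Step 14 (Evans–Tishchenko reduction).
- What may go wrong: the hemiacetal hydride may not reach the hindered C7 carbonyl across the rigid ring; retro-aldol opening or acyl migration may compete.
- Fallback: from 26, acylation with isovaleric anhydride (catalytic DMAP, 0 °C) gives the keto ester F6.
- Corey–Bakshi–Shibata reduction returns to 28. The large difference between quaternary C6 and the C8 methylene lets the catalyst choose the C7 face.

**Further compounds**
F1 | step 12 | C6-(1-ethoxyvinyl) bicyclic acetal | COC(OC)[C@@]2(C)[C@@H]3[C@@H](O[Si](C)(C)C(C)(C)C)CC(=C)[C@H]2[C@@H]3C(C)(C)C(=C)OCC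
F2 | step 12 | keto aldehyde (C9 formyl, C7 methyl ketone) | O=C[C@@]2(C)[C@@H]3[C@@H](O[Si](C)(C)C(C)(C)C)CC(=C)[C@H]2[C@@H]3C(C)(C)C(C)=O
F3 | step 11 | cyclobutylidene nitrile | COC(OC)[C@@]2(C)[C@@H]3[C@@H](O[Si](C)(C)C(C)(C)C)CC(=C)[C@H]2C3=C(C)C#N
F4 | step 11 | secondary nitrile (C6 epimers) | COC(OC)[C@@]2(C)[C@@H]3[C@@H](O[Si](C)(C)C(C)(C)C)CC(=C)[C@H]2[C@@H]3C(C)C#N
F5 | step 11 | tertiary nitrile | COC(OC)[C@@]2(C)[C@@H]3[C@@H](O[Si](C)(C)C(C)(C)C)CC(=C)[C@H]2[C@@H]3C(C)(C)C#N
F6 | step 14 | 9-isovaleryloxy 7-ketone | O=C1C[C@@H](OC(=O)CC(C)C)[C@@]2(C)[C@@H]3[C@@H](O[Si](C)(C)C(C)(C)C)CC(=C)[C@H]2[C@@H]3C1(C)C
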